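The α‑methylene‑γ‑lactone ring (O–C6–C7–C11–C12; germacrane numbering: C1 ketone, C2=C3 furanone olefin, C4=C5, C8 tiglate carbon, C10 quaternary, C11=C13 methylene, C15 CH2OH) is disconnected into an alkenyl bromide at C11, a C5–C6 epoxide, CO and water. One palladium‑catalysed hydroxycarbonylation builds the C11–C12 bond, and the nascent acrylate opens the epoxide at C6 with inversion (O–C6 bond), which sets the cis ring fusion. The step exploits the sp2 character of C11 and the 1,3‑relationship of C6 to C11. The precursor is a furanone‑containing bromoalkenyl epoxide; ring‑closing metathesis then forms the ten‑membered ring.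

Key step: step 11

Assumption: the Z‑enol borinate made with (−)‑Ipc2BOTf is taken to attack the si face of the aldehyde; should the sense be opposite, (+)‑Ipc2BOTf is used instead.

Step 1
Reactants: 1 2‑bromoprop‑2‑en‑1‑ol
Product: 2 [(2‑bromoprop‑2‑en‑1‑yl)oxy](tert‑butyl)dimethylsilane
Conditions: TBSCl, imidazole, CH2Cl2, 0 °C to rt
Reagents that add atoms: tert‑butyldimethylsilyl chloride, CC(C)(C)[Si](C)(C)Cl
Why: Silyl ether formation on a primary allylic alcohol should be clean and masks the future C15 hydroxyl; no stereocentre is involved.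

Step 2
Reactants: 2 [(2‑bromoprop‑2‑en‑1‑yl)oxy](tert‑butyl)dimethylsilane
Product: 3 tert‑butyl(dimethyl)[(2‑methylidenebut‑3‑yn‑1‑yl)oxy]silane
Conditions: ethynylmagnesium bromide, ZnBr2, THF, 0 °C; then 2, Pd(PPh3)4 (3 mol %), rt
Reagents that add atoms: ethynylmagnesium bromide, C#C[Mg]Br
Why: Negishi coupling of the alkenyl bromide with ethynylzinc bromide under zerovalent palladium catalysis should give the terminal 1,3‑enyne directly, without a separate alkyne deprotection.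

Step 3
Reactants: 4 (R)‑citramalic acid
Product: 5 2‑[(4R)‑2,2,4‑trimethyl‑5‑oxo‑1,3‑dioxolan‑4‑yl]acetic acid
Conditions: 2,2‑dimethoxypropane, p‑TsOH (cat.), rt
Reagents that add atoms: 2,2‑dimethoxypropane, COC(C)(C)OC
Why: Acid‑catalysed acetalisation should engage the α‑hydroxy acid as the five‑membered 1,3‑dioxolan‑4‑one and leave the β‑carboxyl free, the C10 stereocentre coming unchanged from the chiral pool.

Step 4
Reactants: 5 2‑[(4R)‑2,2,4‑trimethyl‑5‑oxo‑1,3‑dioxolan‑4‑yl]acetic acid; 6 2,3‑dibromoprop‑1‑ene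
Product: 8 (5R)‑5‑(4‑bromo‑2‑oxopent‑4‑en‑1‑yl)‑2,2,5‑trimethyl‑1,3‑dioxolan‑4‑one, via acid chloride 7 (not isolated)
Conditions: (COCl)2, DMF (cat.), CH2Cl2, 0 °C to rt; evaporate; then 6, In powder, THF, rt
Reagents that add atoms: none
Why: Indium‑mediated Barbier‑type acylation of the acid chloride by the allylindium reagent formed from 6 should give the β,γ‑unsaturated ketone, since allylindium species add only sluggishly to the ketone product and leave the dioxolanone alone.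

Step 5
Reactants: 8 (5R)‑5‑(4‑bromo‑2‑oxopent‑4‑en‑1‑yl)‑2,2,5‑trimethyl‑1,3‑dioxolan‑4‑one; 9 chloroacetaldehyde
Product: 10 (5R)‑5‑[(3S,4S)‑3‑(1‑bromoethenyl)‑5‑chloro‑4‑hydroxy‑2‑oxopentyl]‑2,2,5‑trimethyl‑1,3‑dioxolan‑4‑one
Conditions: (−)‑Ipc2BOTf, iPr2NEt, CH2Cl2, −78 °C; then 9, −78 to −20 °C; H2O2, MeOH, pH 7 buffer, 0 °C
Reagents that add atoms: none
Why: Boron‑mediated syn‑aldol reaction: enolisation should occur at the doubly activated C7 methylene to give the Z‑enol borinate, whose closed chair transition state sets the 6,7‑syn relationship, while the isopinocampheyl ligands on boron (reagent control) select the aldehyde face and so fix C6 and C7 relative to the remote C10 centre.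

Step 6
Reactants: 10 (5R)‑5‑[(3S,4S)‑3‑(1‑bromoethenyl)‑5‑chloro‑4‑hydroxy‑2‑oxopentyl]‑2,2,5‑trimethyl‑1,3‑dioxolan‑4‑one
Product: 12 (3R,5R)‑5‑[(3S,4S)‑2‑bromo‑5‑chloro‑4‑hydroxypent‑1‑en‑3‑yl]‑3‑hydroxy‑3‑methyloxolan‑2‑one, via anti‑diol 11 (not isolated)
Conditions: Me4NBH(OAc)3, MeCN/AcOH, −30 °C; then CSA (cat.), rt
Reagents that add atoms: none
Why: Evans–Saksena reduction delivers hydride intramolecularly from the C6‑bound acetoxyborohydride and should set C8 1,3‑anti to C6, after which acid‑catalysed transacylation of the new C8 hydroxyl onto the dioxolanone (lactonisation with loss of acetone) stores C8–OH and C1 together as a γ‑lactone.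

Step 7
Reactants: 12 (3R,5R)‑5‑[(3S,4S)‑2‑bromo‑5‑chloro‑4‑hydroxypent‑1‑en‑3‑yl]‑3‑hydroxy‑3‑methyloxolan‑2‑one
Product: 13 (3R,5R)‑5‑{(1R)‑2‑bromo‑1‑[(2S)‑oxiran‑2‑yl]prop‑2‑en‑1‑yl}‑3‑hydroxy‑3‑methyloxolan‑2‑one
Conditions: NaH, THF, 0 °C to rt
Reagents that add atoms: none
Why: Intramolecular Williamson etherification (3‑exo‑tet) of the chlorohydrin should close the terminal epoxide with retention at C6, and tetrahydrofuran formation cannot compete because the C8 oxygen is tied up in the lactone.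

Step 8
Reactants: 13 (3R,5R)‑5‑{(1R)‑2‑bromo‑1‑[(2S)‑oxiran‑2‑yl]prop‑2‑en‑1‑yl}‑3‑hydroxy‑3‑methyloxolan‑2‑one; 3 tert‑butyl(dimethyl)[(2‑methylidenebut‑3‑yn‑1‑yl)oxy]silane
Product: 14 (6R,8R,9R)‑10‑bromo‑2‑({[tert‑butyl(dimethyl)silyl]oxy}methyl)‑6,8‑dihydroxy‑6‑methyl‑9‑[(2S)‑oxiran‑2‑yl]undeca‑1,10‑dien‑3‑yn‑5‑one
Conditions: 3, nBuLi, THF, −78 °C; then 13, −78 to −40 °C; aq. NH4Cl
Reagents that add atoms: none
Why: Addition of a lithium acetylide to a γ‑lactone should stop at the ketone stage because the tetrahedral alkoxide collapses only on work‑up, giving the α′‑hydroxy ynone and releasing the C8 hydroxyl, while epoxide and alkenyl bromide are inert to the acetylide at low temperature.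

Step 9
Reactants: 14 (6R,8R,9R)‑10‑bromo‑2‑({[tert‑butyl(dimethyl)silyl]oxy}methyl)‑6,8‑dihydroxy‑6‑methyl‑9‑[(2S)‑oxiran‑2‑yl]undeca‑1,10‑dien‑3‑yn‑5‑one
Product: 15 (2R)‑2‑{(2R,3R)‑4‑bromo‑2‑hydroxy‑3‑[(2S)‑oxiran‑2‑yl]pent‑4‑en‑1‑yl}‑5‑(3‑{[tert‑butyl(dimethyl)silyl]oxy}prop‑1‑en‑2‑yl)‑2‑methylfuran‑3(2H)‑one
Conditions: Ph3PAuNTf2 (3 mol %), toluene, rt
Reagents that add atoms: none
Why: Gold‑catalysed 5‑endo‑dig cycloisomerisation of an α′‑hydroxy ynone, in which the tertiary C10 hydroxyl adds to the alkyne activated by monovalent gold, should form the 3(2H)‑furanone without touching the C10 stereocentre.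

Step 10
Reactants: 15 (2R)‑2‑{(2R,3R)‑4‑bromo‑2‑hydroxy‑3‑[(2S)‑oxiran‑2‑yl]pent‑4‑en‑1‑yl}‑5‑(3‑{[tert‑butyl(dimethyl)silyl]oxy}prop‑1‑en‑2‑yl)‑2‑methylfuran‑3(2H)‑one; 16 tigloyl chloride
Product: 17 (2R,3R)‑4‑bromo‑1‑[(2R)‑5‑(3‑{[tert‑butyl(dimethyl)silyl]oxy}prop‑1‑en‑2‑yl)‑2‑methyl‑3‑oxo‑2,3‑dihydrofuran‑2‑yl]‑3‑[(2S)‑oxiran‑2‑yl]pent‑4‑en‑2‑yl (2E)‑2‑methylbut‑2‑enoate
Conditions: Et3N, DMAP (cat.), CH2Cl2, 0 °C to rt
Reagents that add atoms: none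
Why: DMAP‑catalysed acylation of the only free hydroxyl (C8) by the acid chloride should give the tiglate with the E geometry of the reagent retained.

Step 11
Reactants: 17 (2R,3R)‑4‑bromo‑1‑[(2R)‑5‑(3‑{[tert‑butyl(dimethyl)silyl]oxy}prop‑1‑en‑2‑yl)‑2‑methyl‑3‑oxo‑2,3‑dihydrofuran‑2‑yl]‑3‑[(2S)‑oxiran‑2‑yl]pent‑4‑en‑2‑yl (2E)‑2‑methylbut‑2‑enoate
Product: 19 (1R)‑2‑[(2R)‑5‑(3‑{[tert‑butyl(dimethyl)silyl]oxy}prop‑1‑en‑2‑yl)‑2‑methyl‑3‑oxo‑2,3‑dihydrofuran‑2‑yl]‑1‑[(2R,3R)‑2‑(hydroxymethyl)‑4‑methylidene‑5‑oxooxolan‑3‑yl]ethyl (2E)‑2‑methylbut‑2‑enoate, via acrylic acid 18 (not isolated)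
Conditions: Pd(OAc)2 (5 mol %), Xantphos (6 mol %), CO (1 atm), KOAc, H2O, DMF, 60 °C; then AcOH, 45 °C
Reagents that add atoms: carbon monoxide, [C-]#[O+]; water, O
Why: Zerovalent palladium should insert into the C11–Br bond, CO insertion and hydrolysis of the acyl palladium species then give acrylate 18 (C11–C12 bond), and the carboxylate oxygen opens the neighbouring terminal epoxide at C6 (O–C6 bond). The closest known reaction types are the palladium‑catalysed hydroxycarbonylation of alkenyl bromides and the lactonisation of 4,5‑epoxy acids, run here as a domino. The γ‑lactone closes in the 5‑exo‑tet mode, which is preferred over 6‑endo attack at C5 because only attack at C6 allows backside approach within a five‑membered transition state. No stereocentre is made from a prochiral centre: C6 is inverted stereospecifically (SN2), so the epoxide configuration set in steps 5 to 7 fixes the cis relationship of C5 and C8 on the lactone. The step needs the O–C6 bond to come from the new carboxylate and not from acyl capture by a hydroxyl followed by retention at C6. This is secured because the C6 oxygen is locked in the epoxide, C8 carries the tiglate, C15 is silylated and C10 is part of the furanone, while KOAc removes HBr so that bromide does not open the epoxide first.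

Step 12
Reactants: 19 (1R)‑2‑[(2R)‑5‑(3‑{[tert‑butyl(dimethyl)silyl]oxy}prop‑1‑en‑2‑yl)‑2‑methyl‑3‑oxo‑2,3‑dihydrofuran‑2‑yl]‑1‑[(2R,3R)‑2‑(hydroxymethyl)‑4‑methylidene‑5‑oxooxolan‑3‑yl]ethyl (2E)‑2‑methylbut‑2‑enoate
Product: 20 (1R)‑2‑[(2R)‑5‑(3‑{[tert‑butyl(dimethyl)silyl]oxy}prop‑1‑en‑2‑yl)‑2‑methyl‑3‑oxo‑2,3‑dihydrofuran‑2‑yl]‑1‑[(2R,3R)‑2‑formyl‑4‑methylidene‑5‑oxooxolan‑3‑yl]ethyl (2E)‑2‑methylbut‑2‑enoate
Conditions: Dess–Martin periodinane, NaHCO3, CH2Cl2, 0 °C to rt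
Reagents that add atoms: none
Why: Buffered Dess–Martin oxidation of the primary alcohol should give the aldehyde without epimerising C6 or touching the enone systems.

Step 13
Reactants: 20 (1R)‑2‑[(2R)‑5‑(3‑{[tert‑butyl(dimethyl)silyl]oxy}prop‑1‑en‑2‑yl)‑2‑methyl‑3‑oxo‑2,3‑dihydrofuran‑2‑yl]‑1‑[(2R,3R)‑2‑formyl‑4‑methylidene‑5‑oxooxolan‑3‑yl]ethyl (2E)‑2‑methylbut‑2‑enoate
Product: 21 (1R)‑2‑[(2R)‑5‑(3‑{[tert‑butyl(dimethyl)silyl]oxy}prop‑1‑en‑2‑yl)‑2‑methyl‑3‑oxo‑2,3‑dihydrofuran‑2‑yl]‑1‑[(2S,3R)‑2‑ethenyl‑4‑methylidene‑5‑oxooxolan‑3‑yl]ethyl (2E)‑2‑methylbut‑2‑enoate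
Conditions: Zn, CH2I2, Ti(OiPr)4, THF, rt
Reagents that add atoms: diiodomethane, ICI
Why: Takai‑type methylenation with the gem‑dizinc/titanium reagent is non‑basic and aldehyde‑selective, so the lactone, ester and furanone carbonyls and the epimerisable C6 centre should stay untouched.

Step 14
Reactants: 21 (1R)‑2‑[(2R)‑5‑(3‑{[tert‑butyl(dimethyl)silyl]oxy}prop‑1‑en‑2‑yl)‑2‑methyl‑3‑oxo‑2,3‑dihydrofuran‑2‑yl]‑1‑[(2S,3R)‑2‑ethenyl‑4‑methylidene‑5‑oxooxolan‑3‑yl]ethyl (2E)‑2‑methylbut‑2‑enoate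
Product: 22 [(2Z,4S,8R,9R,11R)‑2‑({[tert‑butyl(dimethyl)silyl]oxy}methyl)‑11‑methyl‑7‑methylidene‑6,12‑dioxo‑5,14‑dioxatricyclo[9.2.1.0(4,8)]tetradeca‑1(13),2‑dien‑9‑yl] (2E)‑2‑methylbut‑2‑enoate
Conditions: second‑generation Hoveyda–Grubbs catalyst (15 mol %), toluene (1 mM), 100 °C
Reagents that add atoms: none
Why: Ring‑closing metathesis: the ruthenium carbene should load on the C5 vinyl group and close onto the 1,1‑disubstituted C4 olefin under high dilution, the bridged ring enforcing the Z (C3/C6 cis) trisubstituted olefin, while the electron‑poor α‑methylene and tiglate olefins stay spectators.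

Step 15
Reactants: 22 [(2Z,4S,8R,9R,11R)‑2‑({[tert‑butyl(dimethyl)silyl]oxy}methyl)‑11‑methyl‑7‑methylidene‑6,12‑dioxo‑5,14‑dioxatricyclo[9.2.1.0(4,8)]tetradeca‑1(13),2‑dien‑9‑yl] (2E)‑2‑methylbut‑2‑enoate
Product: 23 [(2Z,4S,8R,9R,11R)‑2‑(hydroxymethyl)‑11‑methyl‑7‑methylidene‑6,12‑dioxo‑5,14‑dioxatricyclo[9.2.1.0(4,8)]tetradeca‑1(13),2‑dien‑9‑yl] (2E)‑2‑methylbut‑2‑enoate (target)
Conditions: HF·pyridine, pyridine, THF, 0 °C to rt
Reagents that add atoms: none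
Why: Buffered fluoride cleavage of the primary silyl ether (desilylation) should free the C15 hydroxyl without conjugate addition to the α‑methylene lactone or the furanone.

Compound list
1 | 2‑bromoprop‑2‑en‑1‑ol | OCC(Br)=C | starting material
2 | [(2‑bromoprop‑2‑en‑1‑yl)oxy](tert‑butyl)dimethylsilane | C=C(Br)CO[Si](C)(C)C(C)(C)C | intermediate
3 | tert‑butyl(dimethyl)[(2‑methylidenebut‑3‑yn‑1‑yl)oxy]silane | C#CC(=C)CO[Si](C)(C)C(C)(C)C | intermediate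
4 | (R)‑citramalic acid, (2R)‑2‑hydroxy‑2‑methylbutanedioic acid | C[C@@](O)(CC(=O)O)C(=O)O | starting material
5 | 2‑[(4R)‑2,2,4‑trimethyl‑5‑oxo‑1,3‑dioxolan‑4‑yl]acetic acid | CC1(C)OC(=O)[C@@](C)(CC(=O)O)O1 | intermediate
6 | 2,3‑dibromoprop‑1‑ene | C=C(Br)CBr | starting material
7 | 2‑[(4R)‑2,2,4‑trimethyl‑5‑oxo‑1,3‑dioxolan‑4‑yl]acetyl chloride | CC1(C)OC(=O)[C@@](C)(CC(=O)Cl)O1 | intermediate
8 | (5R)‑5‑(4‑bromo‑2‑oxopent‑4‑en‑1‑yl)‑2,2,5‑trimethyl‑1,3‑dioxolan‑4‑one | CC1(C)OC(=O)[C@@](C)(CC(=O)CC(Br)=C)O1 | intermediate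
9 | chloroacetaldehyde | O=CCCl | starting material
10 | (5R)‑5‑[(3S,4S)‑3‑(1‑bromoethenyl)‑5‑chloro‑4‑hydroxy‑2‑oxopentyl]‑2,2,5‑trimethyl‑1,3‑dioxolan‑4‑one | CC1(C)OC(=O)[C@@](C)(CC(=O)[C@@H](C(Br)=C)[C@H](O)CCl)O1 | intermediate
11 | (5R)‑5‑[(2R,3R,4S)‑3‑(1‑bromoethenyl)‑5‑chloro‑2,4‑dihydroxypentyl]‑2,2,5‑trimethyl‑1,3‑dioxolan‑4‑one | CC1(C)OC(=O)[C@@](C)(C[C@@H](O)[C@@H](C(Br)=C)[C@H](O)CCl)O1 | intermediate
12 | (3R,5R)‑5‑[(3S,4S)‑2‑bromo‑5‑chloro‑4‑hydroxypent‑1‑en‑3‑yl]‑3‑hydroxy‑3‑methyloxolan‑2‑one | C[C@@]1(O)C[C@@H](OC1=O)[C@@H](C(Br)=C)[C@H](O)CCl | intermediate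
13 | (3R,5R)‑5‑{(1R)‑2‑bromo‑1‑[(2S)‑oxiran‑2‑yl]prop‑2‑en‑1‑yl}‑3‑hydroxy‑3‑methyloxolan‑2‑one | C[C@@]1(O)C[C@@H](OC1=O)[C@@H](C(Br)=C)[C@H]1CO1 | intermediate
14 | (6R,8R,9R)‑10‑bromo‑2‑({[tert‑butyl(dimethyl)silyl]oxy}methyl)‑6,8‑dihydroxy‑6‑methyl‑9‑[(2S)‑oxiran‑2‑yl]undeca‑1,10‑dien‑3‑yn‑5‑one | C=C(CO[Si](C)(C)C(C)(C)C)C#CC(=O)[C@](C)(O)C[C@@H](O)[C@@H](C(Br)=C)[C@H]1CO1 | intermediate
15 | (2R)‑2‑{(2R,3R)‑4‑bromo‑2‑hydroxy‑3‑[(2S)‑oxiran‑2‑yl]pent‑4‑en‑1‑yl}‑5‑(3‑{[tert‑butyl(dimethyl)silyl]oxy}prop‑1‑en‑2‑yl)‑2‑methylfuran‑3(2H)‑one | C=C(CO[Si](C)(C)C(C)(C)C)C1=CC(=O)[C@@](C)(C[C@@H](O)[C@@H](C(Br)=C)[C@H]2CO2)O1 | intermediate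
16 | tigloyl chloride, (2E)‑2‑methylbut‑2‑enoyl chloride | C/C=C(\C)C(=O)Cl | starting material
17 | (2R,3R)‑4‑bromo‑1‑[(2R)‑5‑(3‑{[tert‑butyl(dimethyl)silyl]oxy}prop‑1‑en‑2‑yl)‑2‑methyl‑3‑oxo‑2,3‑dihydrofuran‑2‑yl]‑3‑[(2S)‑oxiran‑2‑yl]pent‑4‑en‑2‑yl (2E)‑2‑methylbut‑2‑enoate | C=C(CO[Si](C)(C)C(C)(C)C)C1=CC(=O)[C@@](C)(C[C@@H](OC(=O)/C(C)=C/C)[C@@H](C(Br)=C)[C@H]2CO2)O1 | intermediate
18 | (3R,4R)‑5‑[(2R)‑5‑(3‑{[tert‑butyl(dimethyl)silyl]oxy}prop‑1‑en‑2‑yl)‑2‑methyl‑3‑oxo‑2,3‑dihydrofuran‑2‑yl]‑2‑methylidene‑4‑{[(2E)‑2‑methylbut‑2‑enoyl]oxy}‑3‑[(2S)‑oxiran‑2‑yl]pentanoic acid | C=C(CO[Si](C)(C)C(C)(C)C)C1=CC(=O)[C@@](C)(C[C@@H](OC(=O)/C(C)=C/C)[C@@H](C(=C)C(=O)O)[C@H]2CO2)O1 | intermediate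
19 | (1R)‑2‑[(2R)‑5‑(3‑{[tert‑butyl(dimethyl)silyl]oxy}prop‑1‑en‑2‑yl)‑2‑methyl‑3‑oxo‑2,3‑dihydrofuran‑2‑yl]‑1‑[(2R,3R)‑2‑(hydroxymethyl)‑4‑methylidene‑5‑oxooxolan‑3‑yl]ethyl (2E)‑2‑methylbut‑2‑enoate | C=C1C(=O)O[C@@H](CO)[C@H]1[C@H](OC(=O)/C(C)=C/C)C[C@@]1(C)OC(C(=C)CO[Si](C)(C)C(C)(C)C)=CC1=O | intermediate
20 | (1R)‑2‑[(2R)‑5‑(3‑{[tert‑butyl(dimethyl)silyl]oxy}prop‑1‑en‑2‑yl)‑2‑methyl‑3‑oxo‑2,3‑dihydrofuran‑2‑yl]‑1‑[(2R,3R)‑2‑formyl‑4‑methylidene‑5‑oxooxolan‑3‑yl]ethyl (2E)‑2‑methylbut‑2‑enoate | C=C1C(=O)O[C@@H](C=O)[C@H]1[C@H](OC(=O)/C(C)=C/C)C[C@@]1(C)OC(C(=C)CO[Si](C)(C)C(C)(C)C)=CC1=O | intermediate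
21 | (1R)‑2‑[(2R)‑5‑(3‑{[tert‑butyl(dimethyl)silyl]oxy}prop‑1‑en‑2‑yl)‑2‑methyl‑3‑oxo‑2,3‑dihydrofuran‑2‑yl]‑1‑[(2S,3R)‑2‑ethenyl‑4‑methylidene‑5‑oxooxolan‑3‑yl]ethyl (2E)‑2‑methylbut‑2‑enoate | C=C1C(=O)O[C@@H](C=C)[C@H]1[C@H](OC(=O)/C(C)=C/C)C[C@@]1(C)OC(C(=C)CO[Si](C)(C)C(C)(C)C)=CC1=O | intermediate
22 | [(2Z,4S,8R,9R,11R)‑2‑({[tert‑butyl(dimethyl)silyl]oxy}methyl)‑11‑methyl‑7‑methylidene‑6,12‑dioxo‑5,14‑dioxatricyclo[9.2.1.0(4,8)]tetradeca‑1(13),2‑dien‑9‑yl] (2E)‑2‑methylbut‑2‑enoate | C=C1C(=O)O[C@H]2/C=C(/CO[Si](C)(C)C(C)(C)C)C3=CC(=O)[C@@](C)(C[C@@H](OC(=O)/C(C)=C/C)[C@@H]12)O3 | intermediate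
23 | [(2Z,4S,8R,9R,11R)‑2‑(hydroxymethyl)‑11‑methyl‑7‑methylidene‑6,12‑dioxo‑5,14‑dioxatricyclo[9.2.1.0(4,8)]tetradeca‑1(13),2‑dien‑9‑yl] (2E)‑2‑methylbut‑2‑enoate; germacrane descriptors 6S,7R,8R,10R | C=C1C(=O)O[C@H]2/C=C(/CO)C3=CC(=O)[C@@](C)(C[C@@H](OC(=O)/C(C)=C/C)[C@@H]12)O3 | target

Total step count: 15. Longest linear sequence: 13 steps (steps 3 to 15, from (R)‑citramalic acid).

Steps most likely to fail

Step 14 (ring closure). The carbene formed at the C5 vinyl group, which sits next to the lactone oxygen, may initiate slowly or rest as a chelate, so that intermolecular metathesis and oligomerisation outrun closure of the strained bridged ring. The fallback changes the substrate to a relay design. It sets out from aldehyde 20: Wittig olefination with the ylide of (hex‑5‑en‑1‑yl)triphenylphosphonium bromide (KHMDS, THF, −78 °C) would give the (Z)‑hepta‑1,6‑dienyl relay substrate F1. With the second‑generation Hoveyda–Grubbs catalyst the ruthenium would load on the remote, unhindered terminal olefin, expel cyclopentene and arrive intramolecularly as the C5 alkylidene, which then closes onto the C4 olefin. The fallback returns to the route at 22.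

Step 11 (key step). Acetate, bromide or water may open the epoxide before the carboxylate exists; the lactone would then close through a C6 hydroxyl with retention and give the C6 epimer. The fallback keeps both bonds in one operation but takes C12 and the ring oxygen from CO2. It sets out from 17: Miyaura borylation (B2pin2, PdCl2(dppf), KOPh, toluene, 50 °C) would give the alkenyl pinacol boronate F2. Copper‑catalysed carboxylation ((IPr)CuCl, KOtBu, CO2 (1 atm), THF, 65 °C; then AcOH) would form the potassium acrylate, which opens the epoxide at C6 in the same flask. The fallback returns to the route at 19.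

Step 4 (ketone formation). The allylindium reagent may add a second time to the ketone, or the β,γ‑unsaturated ketone may slip into conjugation. The fallback builds the C7–C8 bond at the aldehyde oxidation level. It sets out from 5: reduction of the free carboxyl with BH3·SMe2 (THF, 0 °C) would give the primary alcohol F3, and Dess–Martin oxidation the aldehyde F4. Aqueous indium Barbier allylation with 6 (In, THF/H2O) would give the bromohomoallylic alcohol F5 as a mixture of C8 epimers, and a second Dess–Martin oxidation would converge both on ketone 8, where the fallback returns to the route.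

Further compounds
F1 | step 14 | (1R)‑1‑{(2S,3R)‑2‑[(1Z)‑hepta‑1,6‑dien‑1‑yl]‑4‑methylidene‑5‑oxooxolan‑3‑yl}‑2‑[(2R)‑5‑(3‑{[tert‑butyl(dimethyl)silyl]oxy}prop‑1‑en‑2‑yl)‑2‑methyl‑3‑oxo‑2,3‑dihydrofuran‑2‑yl]ethyl (2E)‑2‑methylbut‑2‑enoate | C=C1C(=O)O[C@@H](/C=C\CCCC=C)[C@H]1[C@H](OC(=O)/C(C)=C/C)C[C@@]1(C)OC(C(=C)CO[Si](C)(C)C(C)(C)C)=CC1=O
F2 | step 11 | (2R,3R)‑1‑[(2R)‑5‑(3‑{[tert‑butyl(dimethyl)silyl]oxy}prop‑1‑en‑2‑yl)‑2‑methyl‑3‑oxo‑2,3‑dihydrofuran‑2‑yl]‑3‑[(2S)‑oxiran‑2‑yl]‑4‑(4,4,5,5‑tetramethyl‑1,3,2‑dioxaborolan‑2‑yl)pent‑4‑en‑2‑yl (2E)‑2‑methylbut‑2‑enoate | C=C(CO[Si](C)(C)C(C)(C)C)C1=CC(=O)[C@@](C)(C[C@@H](OC(=O)/C(C)=C/C)[C@@H](C(=C)B2OC(C)(C)C(C)(C)O2)[C@H]3CO3)O1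
F3 | step 4 | (5R)‑5‑(2‑hydroxyethyl)‑2,2,5‑trimethyl‑1,3‑dioxolan‑4‑one | CC1(C)OC(=O)[C@@](C)(CCO)O1
F4 | step 4 | 2‑[(4R)‑2,2,4‑trimethyl‑5‑oxo‑1,3‑dioxolan‑4‑yl]acetaldehyde | CC1(C)OC(=O)[C@@](C)(CC=O)O1
F5 | step 4 | (5R)‑5‑(4‑bromo‑2‑hydroxypent‑4‑en‑1‑yl)‑2,2,5‑trimethyl‑1,3‑dioxolan‑4‑one, both epimers at the carbinol carbon | CC1(C)OC(=O)[C@@](C)(CC(O)CC(Br)=C)O1
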